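# Petrosin A by ring-rearrangement metathesis of a cyclopentenyl amine: synthesis proposal

Numbering follows quinolizidin-2-one numbering. Primed locants belong to the second unit. Ca to Ce are the five chain carbons counted from C9 (or C9').

## Analysis of the target

Petrosin A (38, C30H50N2O2) consists of two quinolizidin-2-one units (ring A: N5, C4, C3, C2, C1, C9a; ring B: N5, C6, C7, C8, C9, C9a). Two pentamethylene chains tie them head to tail, C9 to C1' and C9' to C1, so that C1, C9a and C9 of each unit plus ten CH2 groups form a 16-membered carbocycle. Each unit has four stereocentres, which the SMILES gives as 1R,3R,9S,9aS and 1'S,3'S,9'R,9a'R, so the units are mirror images and the molecule is a meso compound with a centre of inversion. Within a unit H9 and H9a are anti, H1 and H9a are syn, and the C3 methyl group is trans to the chain on C1. In the trans-fused chair–chair form this places the C9 chain and the methyl group equatorial and the C1 chain axial, which avoids the syn-pentane contact of two equatorial chains at the peri positions C1 and C9. Each nitrogen is β to the C2 ketone along two paths (C9a–C1 and C4–C3), so 38 is a twofold Mannich base: C1 and C3 epimerise by enolisation, C9a by retro-Mannich or retro-Michael opening, and strong base, hot acid and dissolving metals all endanger it. Only C9 and C9' cannot be corrected once set, and they are of opposite sense, so both enantiomers of a C9-defined piperidine must be made, paired crosswise and head to tail, and closed to a 16-membered ring without touching C9. The strategy rests on the unbroken five-carbon run C8–C9–Ca–Cb–Cc: joined at its ends by a Cc=C8 double bond, it is a cyclopent-2-enyl group on C9a whose allylic carbon is C9.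

## Retrosynthetic reasoning

**38 to 37 (no bond cut).** C1, C3 and, more slowly, C9a are mobile in a β-amino ketone. They are left to a final equilibration of the stereoisomer mixture 37. The stereochemical problem then reduces to C9 and C9'. The forward step has to reach the most stable member of the 9S,9'R manifold.

**37 to 34 and 35 (N5–C4 and C3–C4, twice).** C4 is the only unsubstituted ring-A carbon, and it lies between the nitrogen and the enolisable C3, so it is a formaldehyde (35) carbon. Cutting the other Mannich bond, C9a–C1, would break the macrocycle and give up C9a. The cut removes two rings and two stereocentres and leaves the macrocyclic bis(piperidine) bis(ethyl ketone) 34. In the forward direction each iminium ion must be captured by the C3 enol in a six-membered closure.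

**34 to 32 and 33, and 32 to 31 (C2–C3, twice).** The ethyl groups come from ethylmagnesium bromide (33) and the bis(N-methoxy-N-methylamide) 32, which is made from the diester 31. Keeping C2 at the ester level until this point means that C1 is the only α-position while the chains are attached. A ketone would offer two competing α-positions.

**31 to 30 to 29 (bridge C9···C1' between Cc and Cd).** The but-3-enyl group on C9 and an allyl group on C1' both end at this point, so ring-closing metathesis of 29 followed by hydrogenation gives exactly five CH2 groups. The forward step has to prefer the 16-membered ring over oligomers and leave the other alkenes alone.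

**29 to 14 and 27 (C1–Ce' of the bridge C9'···C1).** Direct cross-metathesis of two halves that each carry two unhindered terminal alkenes would be statistical in partner and in orientation. An ester enolate (from 14, 9S series) and an allylic bromide (27, 9'R series) can combine in only one way, so the crosswise head-to-tail pairing is enforced.

**27 to 26, 24 and 22.** The bromide comes from the allylic alcohol 26. The allyl group on C1' comes from allyl bromide (9) and the enolate of 24. The two extra bridge carbons Cd' and Ce' come from cross-metathesis of the butenyl group of 22 with (Z)-but-2-ene-1,4-diol (23). The order matters: the cross-metathesis is run while 22 has a single terminal alkene.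

**14 and 22 to 11 and 19.** Only the oxidation level changes (acetal, aldehyde 12/20, acid 13/21, ester). The acetal is the form in which C2 passes safely through the nitronate and metathesis chemistry.

**11 to 10 (key disconnection, C7=C8).** Ring B is opened at its alkene and the butenyl terminus is folded back onto C8. This gives the N-allyl cyclopent-2-enyl carbamate 10, an isomer of 11. One catalytic step then builds ring B and releases a chain stub of the right length, and C9 is carried through unchanged. The nitrogen carries a tert-butyl carbamate and not a sulfonamide, for two reasons. A sulfonamide would later need reducing metals that the ketones of 34 cannot survive. It would also be a good leaving group β to the ester enolates.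

**10 to 8 and 9; 8 to 6; 6 to 5 and 3 (N–allyl, then C9–C9a).** The C9–C9a bond is made by asymmetric allylic alkylation of the racemic carbonate 5 with the nitronate of 3. The two hands of one ligand give the two series (6 and 15). C9a is not controlled there and is fixed by separation at the carbamate stage (8, 17).

**3 to 2 to 1; 5 to 4.** Conjugate addition of nitrite to acrolein (1) and acetalisation give 3. Acylation of cyclopent-2-en-1-ol (4) gives 5.

## Alternatives that were turned down

**Alternative 1: double Wittig union of complete bicycles.**

- *Disconnection:* both bridges are cut between Cc and Cd, with rings A and B finished and C2 masked as dioxolanes.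
- *Forward key step:* a half with two ylide termini (A1) meets the mirror-image-core half with two aldehyde termini (A2). The first olefination joins them and the second closes the macrocycle to the (Z,Z)-diene bis-ketal A3.
- *For it:* an ylide can only react with an aldehyde, so neither self-pairing nor head-to-head union is possible, and only hydrogenation and ketal hydrolysis remain. On pairing control and late convergence it is stronger than the chosen route, which needs one alkylation and one separate ring closure to reach the same certainty.
- *Against it:*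
  - A1 and A2 are two different compounds, so two full syntheses of four-stereocentre bicycles with different arms are needed, and the key step builds none of the four small rings.
  - The halide precursor of A1 holds a leaving group three carbons from C9, within easy reach of the basic N5 (six-membered quaternisation).
  - The unstabilised ylides are strong bases facing the enolisable CH2CHO arm of A2.
  - One flask has to serve a bimolecular and a macrocyclising olefination, whose concentration demands conflict.
- *Comparison:* the chosen strategy offers one sequence run with two ligand hands, a nitrogen that stays non-basic until the last two steps, and ring B plus chain stub from a single isomerisation.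

**Alternative 2: carbocyclic macrocycle, late photochemical nitrogen insertion.**

- *Disconnection:* N5–C9a and N5'–C9a' are cut, C9a is bound to C6 in a cyclopentane, and N5=C6 forms a seven-membered cyclic nitrone.
- *Forward key step:* irradiation of the bis-nitrone A4 gives the bis-oxaziridine A5, in which C9a shifts from C6 to nitrogen to give the bis(quinolizidine-2,6-dione) A6.
- *For it:* the macrocycle is assembled without any amine present, and the 1,2-shift retains configuration at C9a. On that point it is stronger than the chosen route, which has to separate C9a epimers.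
- *Against it:*
  - The migrating bond is the one anti to the nitrogen lone pair in A5, so C9a-versus-C7 migration depends on a configuration that must come out right at two sites.
  - The C2 ketones absorb in the same region and invite their own photochemistry.
  - A6 then needs two lactams reduced in the presence of two ketones, which means extra protection and redox steps.
  - Each half of A4 requires a fused five–seven carbobicycle with four stereocentres before the key step.
- *Comparison:* the chosen strategy puts nitrogen in at the amine oxidation level from the start and reaches ring B in five steps from commercial materials.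

**Alternative 3: nickel-mediated ynal cyclisation of a macrocyclic diyne.**

- *Disconnection:* C1–C2 and C1'–C2' are cut, C1≡Ce lies in the macrocycle and C2 is an aldehyde on the N-substituent.
- *Forward key step:* Ni(cod)2, PBu3 and Et3SiH turn the diyne dialdehyde A7 into the bis(allylic triethylsilyl ether) A8, closing both rings A.
- *For it:* two rings form in one catalytic operation, no enolate chemistry is needed next to C9a, and alkynes are convenient handles for building the large ring. In rings formed per step it beats the chosen key step.
- *Against it:*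
  - The N–CH2–CH(CH3)–CHO arms of A7 are Mannich bases of an aldehyde. They lose the amine by β-elimination and racemise at C3 with ease.
  - Two tertiary propargylic amines compete for zerovalent nickel.
  - Turning two linear alkyne units of a 16-membered ring into exocyclic trisubstituted alkenes raises transannular strain twice.
  - A8 still needs alkene hydrogenation, desilylation and oxidation of two amino alcohols.
- *Comparison:* the chosen strategy keeps every labile β-amino carbonyl unit out of the route until the last two steps and lets C1 be set by the same equilibration that A8 would need in the end.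

Key step: step 7

Assumption 1: the (R,R) ligand is taken to give the 9S series and the (S,S) ligand the 9R series; both series are made and each is used once, so an opposite sense of induction would only exchange the ligand labels of steps 4 and 11.

Assumption 2: C1/C1' (from 26 and 29 on) and C3/C3' (in 37) are carried as epimer mixtures and written without descriptor; they are set in step 27 on the premise that the arrangement of 38 is the most stable one of the 9S,9'R manifold.

## Steps

Step 1
Reactants: 1 acrolein
Product: 2 3-nitropropanal
Conditions: NaNO2, AcOH, THF/H2O, 0 °C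
Reagents that add atoms: sodium nitrite, [Na+].[O-]N=O
Why: Conjugate (Michael) addition of nitrite through nitrogen to the enal, with acetic acid protonating the enolate; the cold, buffered medium keeps the aldehyde from polymerising and from losing nitrite again.

Step 2
Reactants: 2 3-nitropropanal
Product: 3 1,1-dimethoxy-3-nitropropane
Conditions: HC(OMe)3, TsOH·H2O (cat.), MeOH, rt
Reagents that add atoms: trimethyl orthoformate, COC(OC)OC
Why: Acid-catalysed acetalisation driven by the orthoformate. With no enolisable carbonyl left, only the CH2NO2 group is acidic in step 4 and β-loss of nitrite is shut off.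

Step 3
Reactants: 4 cyclopent-2-en-1-ol (racemic)
Product: 5 cyclopent-2-en-1-yl methyl carbonate (racemic)
Conditions: ClCO2Me, pyridine, CH2Cl2, 0 °C
Reagents that add atoms: methyl chloroformate, COC(=O)Cl
Why: O-Acylation of the allylic alcohol. The carbonate is chosen because its ionisation releases CO2 and methoxide, the base needed in steps 4 and 11, and racemic material suffices because ionisation gives a symmetric allyl unit.

Step 4
Reactants: 5 cyclopent-2-en-1-yl methyl carbonate; 3 1,1-dimethoxy-3-nitropropane
Product: 6 (S)-3-(3,3-dimethoxy-1-nitropropyl)cyclopent-1-ene, epimer pair at the nitro carbon (C9a)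
Conditions: Pd2(dba)3·CHCl3 (2.5 mol %), (R,R)-DACH-phenyl diphosphine [(1R,2R)-N,N'-bis(2-diphenylphosphanylbenzoyl)cyclohexane-1,2-diamine] (7.5 mol %), 3 (2 equiv), CH2Cl2, rt
Reagents that add atoms: none
Why: Asymmetric allylic alkylation (Tsuji–Trost type) with a nitronate: both enantiomers of 5 ionise to the same symmetric cyclopentenyl complex of divalent palladium, and the methoxide set free deprotonates 3. The chiral pocket steers the nitronate to one allyl terminus and so sets C9 (S); the nitro carbon C9a forms without useful control and stays epimerisable, hence the epimer pair.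

Step 5
Reactants: 6 (S)-3-(3,3-dimethoxy-1-nitropropyl)cyclopent-1-ene
Product: 8 tert-butyl N-{(1R)-1-[(1S)-cyclopent-2-en-1-yl]-3,3-dimethoxypropyl}carbamate, via primary amine 7 (not isolated)
Conditions: Zn dust, AcOH, MeOH, 0 °C to rt; then Et3N, Boc2O, same flask, rt; chromatographic separation of the C9a epimers
Reagents that add atoms: di-tert-butyl dicarbonate, CC(C)(C)OC(=O)OC(=O)OC(C)(C)C
Why: Metal/acid reduction of an aliphatic nitro group (the alkene is inert and acetal exchange in MeOH only regenerates the acetal), followed by carbamate formation. C9a is configurationally stable from here on, so it is fixed by separation: the 1R,1'S isomer, which has H9/H9a anti after ring closure, is carried on.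

Step 6
Reactants: 8 carbamate of step 5; 9 allyl bromide
Product: 10 tert-butyl N-allyl-N-{(1R)-1-[(1S)-cyclopent-2-en-1-yl]-3,3-dimethoxypropyl}carbamate
Conditions: NaH, allyl bromide, DMF, 0 °C to rt
Reagents that add atoms: allyl bromide (9), C=CCBr
Why: SN2 N-alkylation of the carbamate anion with a reactive allylic halide; acetal, alkene and both stereocentres are untouched.

Step 7
Reactants: 10 N-allyl cyclopentenyl carbamate
Product: 11 tert-butyl (2R,3S)-3-(but-3-en-1-yl)-2-(2,2-dimethoxyethyl)-3,6-dihydro-2H-pyridine-1-carboxylate
Conditions: RuCl2(=CHPh)(PCy3)(H2IMes) (second-generation Grubbs catalyst, 5 mol %), 1,4-benzoquinone (10 mol %), ethylene (1 atm), CH2Cl2 (0.01 M), 40 °C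
Reagents that add atoms: none
Why: Ring-rearrangement metathesis, the ring-opening/ring-closing domino known for N-allyl cycloalkenyl amine derivatives. The catalyst initiates at the only terminal alkene and gives the alkylidene Ru=C7H–C6H2–N5. Intramolecular [2+2] cycloaddition to the cyclopentene double bond with C7 bound to C8, followed by cycloreversion, closes ring B in a six-membered ring-closing-metathesis mode through the new C7=C8 bond and cuts the carbocycle in the same event. Ruthenium is left on Cc and is handed to ethylene or to the next molecule of 10, which frees the but-3-enyl terminus, so the net change is an isomerisation. The required regiochemistry is fixed by the tether: the opposite metallacycle would give an eight-membered azacycle, and a path that begins with ethenolysis of the cyclopentene reaches the same six-membered ring through the C9 vinyl group. Both sides hold one cis ring alkene and one terminal alkene, so the driving force is the exchange of cyclopentene strain for an almost strain-free tetrahydropyridine. No stereocentre is formed: C9 and C9a are not reacting centres, so 1R,1'S in 10 becomes 2R,3S in 11, and benzoquinone intercepts ruthenium hydrides that could move C7=C8 towards C9. Ethylene and dilution hold back cross-metathesis oligomers, and the carbamate keeps nitrogen from binding ruthenium.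

Step 8
Reactants: 11 tetrahydropyridine acetal
Product: 12 tert-butyl (2R,3S)-3-(but-3-en-1-yl)-2-(2-oxoethyl)-3,6-dihydro-2H-pyridine-1-carboxylate
Conditions: TsOH·H2O (10 mol %), THF/H2O 4:1, rt
Reagents that add atoms: water, O
Why: Acid-catalysed acetal hydrolysis; dilute acid at room temperature leaves the tert-butyl carbamate intact, and the tertiary carbamate cannot add to the aldehyde.

Step 9
Reactants: 12 aldehyde
Product: 13 2-[(2R,3S)-1-(tert-butoxycarbonyl)-3-(but-3-en-1-yl)-1,2,3,6-tetrahydropyridin-2-yl]acetic acid
Conditions: NaClO2, NaH2PO4, 2-methylbut-2-ene, t-BuOH/H2O, rt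
Reagents that add atoms: sodium chlorite, [Na+].[O-]Cl=O
Why: Pinnick oxidation; the buffered chlorite oxidises only the aldehyde, and the sacrificial alkene takes up the hypochlorite that would otherwise attack the two alkenes.

Step 10
Reactants: 13 acid
Product: 14 methyl 2-[(2R,3S)-1-(tert-butoxycarbonyl)-3-(but-3-en-1-yl)-1,2,3,6-tetrahydropyridin-2-yl]acetate
Conditions: MeI, K2CO3, DMF, rt
Reagents that add atoms: iodomethane, CI
Why: O-Alkylation of the carboxylate; the weak base does not provoke β-elimination of the carbamate nitrogen.

Step 11
Reactants: 5 cyclopent-2-en-1-yl methyl carbonate; 3 1,1-dimethoxy-3-nitropropane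
Product: 15 (R)-3-(3,3-dimethoxy-1-nitropropyl)cyclopent-1-ene, epimer pair at the nitro carbon (C9a')
Conditions: Pd2(dba)3·CHCl3 (2.5 mol %), (S,S)-DACH-phenyl diphosphine (7.5 mol %), 3 (2 equiv), CH2Cl2, rt
Reagents that add atoms: none
Why: The same asymmetric allylic alkylation as step 4 with the mirror-image ligand, which directs the nitronate to the other allyl terminus and sets C9' (R).

Step 12
Reactants: 15 (R)-3-(3,3-dimethoxy-1-nitropropyl)cyclopent-1-ene
Product: 17 tert-butyl N-{(1S)-1-[(1R)-cyclopent-2-en-1-yl]-3,3-dimethoxypropyl}carbamate, via primary amine 16 (not isolated)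
Conditions: Zn dust, AcOH, MeOH, 0 °C to rt; then Et3N, Boc2O, same flask, rt; chromatographic separation of the C9a' epimers
Reagents that add atoms: di-tert-butyl dicarbonate, CC(C)(C)OC(=O)OC(=O)OC(C)(C)C
Why: Nitro reduction and carbamate formation as in step 5; the enantiomer of 8 has the same chromatographic behaviour, so the 1S,1'R isomer is collected in the same way.

Step 13
Reactants: 17 carbamate of step 12; 9 allyl bromide
Product: 18 tert-butyl N-allyl-N-{(1S)-1-[(1R)-cyclopent-2-en-1-yl]-3,3-dimethoxypropyl}carbamate
Conditions: NaH, allyl bromide, DMF, 0 °C to rt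
Reagents that add atoms: allyl bromide (9), C=CCBr
Why: SN2 N-allylation of the carbamate anion, as in step 6.

Step 14
Reactants: 18 N-allyl cyclopentenyl carbamate (mirror series)
Product: 19 tert-butyl (2S,3R)-3-(but-3-en-1-yl)-2-(2,2-dimethoxyethyl)-3,6-dihydro-2H-pyridine-1-carboxylate
Conditions: RuCl2(=CHPh)(PCy3)(H2IMes) (5 mol %), 1,4-benzoquinone (10 mol %), ethylene (1 atm), CH2Cl2 (0.01 M), 40 °C
Reagents that add atoms: none
Why: Ring-rearrangement metathesis as in step 7 on the enantiomer; ring B' closes through C7'=C8', and C9' and C9a' are carried over unchanged.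

Step 15
Reactants: 19 tetrahydropyridine acetal (mirror series)
Product: 20 tert-butyl (2S,3R)-3-(but-3-en-1-yl)-2-(2-oxoethyl)-3,6-dihydro-2H-pyridine-1-carboxylate
Conditions: TsOH·H2O (10 mol %), THF/H2O 4:1, rt
Reagents that add atoms: water, O
Why: Acetal hydrolysis as in step 8.

Step 16
Reactants: 20 aldehyde (mirror series)
Product: 21 2-[(2S,3R)-1-(tert-butoxycarbonyl)-3-(but-3-en-1-yl)-1,2,3,6-tetrahydropyridin-2-yl]acetic acid
Conditions: NaClO2, NaH2PO4, 2-methylbut-2-ene, t-BuOH/H2O, rt
Reagents that add atoms: sodium chlorite, [Na+].[O-]Cl=O
Why: Pinnick oxidation as in step 9.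

Step 17
Reactants: 21 acid (mirror series)
Product: 22 methyl 2-[(2S,3R)-1-(tert-butoxycarbonyl)-3-(but-3-en-1-yl)-1,2,3,6-tetrahydropyridin-2-yl]acetate
Conditions: MeI, K2CO3, DMF, rt
Reagents that add atoms: iodomethane, CI
Why: Carboxylate O-alkylation as in step 10.

Step 18
Reactants: 22 methyl ester (mirror series); 23 (Z)-but-2-ene-1,4-diol
Product: 24 methyl 2-{(2S,3R)-1-(tert-butoxycarbonyl)-3-[(3E)-5-hydroxypent-3-en-1-yl]-1,2,3,6-tetrahydropyridin-2-yl}acetate
Conditions: RuCl2(=CHPh)(PCy3)(H2IMes) (5 mol %), 1,4-benzoquinone (10 mol %), 23 (4 equiv), CH2Cl2/THF, 40 °C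
Reagents that add atoms: (Z)-but-2-ene-1,4-diol (23), OC/C=C\CO
Why: Olefin cross-metathesis of the single terminal alkene of 22 with an excess of a symmetric partner that delivers the same CH–CH2OH unit from either end, which adds Cd' and Ce'. The unstrained ring alkene next to the C9' branch stays out, and the alkene geometry (E expected) is irrelevant because it is hydrogenated later.

Step 19
Reactants: 24 allylic alcohol ester; 9 allyl bromide
Product: 26 methyl 2-{(2R,3R)-1-(tert-butoxycarbonyl)-3-[(3E)-5-hydroxypent-3-en-1-yl]-1,2,3,6-tetrahydropyridin-2-yl}pent-4-enoate (same spatial arrangement at the ring carbons as in 24; epimers at the ester α-carbon C1'), via dilithio alkoxide enolate 25 (not isolated)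
Conditions: LiN(iPr)2 (2.2 equiv), THF, −78 °C; allyl bromide (1.2 equiv), −78 to −30 °C
Reagents that add atoms: allyl bromide (9), C=CCBr
Why: Ester enolate alkylation. The first equivalent of base holds the hydroxyl as a lithium alkoxide, a poor nucleophile in cold THF, so C-allylation wins, as in alkylations of hydroxy ester dianions. A carbamate nitrogen is a poor leaving group, so the β-amino enolate should persist at low temperature; C1' forms without reliable facial bias and is left as an epimer mixture because it stays α to a carbonyl until step 27.

Step 20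
Reactants: 26 C1'-allylated allylic alcohol
Product: 27 methyl 2-{(2R,3R)-1-(tert-butoxycarbonyl)-3-[(3E)-5-bromopent-3-en-1-yl]-1,2,3,6-tetrahydropyridin-2-yl}pent-4-enoate (C1' epimers)
Conditions: CBr4, PPh3, CH2Cl2, 0 °C
Reagents that add atoms: carbon tetrabromide, BrC(Br)(Br)Br
Why: Appel reaction of a primary allylic alcohol under neutral conditions that carbamate, ester and alkenes tolerate.

Step 21
Reactants: 14 methyl ester (9S series); 27 allylic bromide (9'R series)
Product: 29 open head-to-tail dimer: C1 of the 9S,9aS unit bonded through an (E)-CH2CH=CHCH2CH2 bridge to C9' of the 9'R,9a'R unit, but-3-enyl on C9, allyl on C1', two N-Boc groups, two methyl esters (C1 and C1' epimers), via lithium enolate 28 (not isolated)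
Conditions: LiN(iPr)2 (1.05 equiv), THF, −78 °C; then 27 (1.0 equiv), DMPU, −78 to −40 °C
Reagents that add atoms: none
Why: SN2 alkylation of an ester enolate by a primary allylic bromide, one of the fastest carbon electrophiles, so the reaction can finish before the enolate is warmed. The nucleophile exists only in the 9S half and the electrophile only in the 9'R half, which enforces crosswise, head-to-tail union; C1 is again left as an epimer mixture.

Step 22
Reactants: 29 open dimer
Product: 30 16-membered macrocyclic tetraene bis(N-Boc) dimethyl diester (C7=C8 and C7'=C8' in rings B, E alkene in the bridge C9'···C1, new E/Z alkene Cc=Cd in the bridge C9···C1')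
Conditions: RuCl2(=CHPh)(PCy3)2 (first-generation Grubbs catalyst, 2 × 10 mol %), CH2Cl2 (1 mM), reflux
Reagents that add atoms: none
Why: Macrocyclic ring-closing metathesis of the two terminal alkenes with loss of ethylene. This catalyst turns over terminal alkenes but hardly touches 1,2-disubstituted ones, so the first bridge and the ring alkenes should stay out of the exchange. Allylic strain with the N-Boc group holds the C9a substituent axial and the trans C9 arm pseudoaxial, so the two arms of each unit diverge; this disfavours eight-membered closure and suits the large ring.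

Step 23
Reactants: 30 macrocyclic tetraene
Product: 31 saturated macrocyclic bis(N-Boc-piperidine) dimethyl diester
Conditions: H2 (1 atm), PtO2, EtOAc, rt
Reagents that add atoms: none
Why: Heterogeneous hydrogenation of four disubstituted alkenes. Platinum dioxide is preferred to palladium because it causes far less double-bond migration, and migration of C7=C8 towards C9 would erase the only stereocentre that cannot be corrected.

Step 24
Reactants: 31 macrocyclic diester
Product: 32 macrocyclic bis(N-methoxy-N-methylamide)
Conditions: MeNH(OMe)·HCl (6 equiv), iPrMgCl (12 equiv), THF, −20 to 0 °C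
Reagents that add atoms: N,O-dimethylhydroxylamine hydrochloride, CNOC.Cl
Why: Aminolysis of methyl esters by the magnesium amide of N,O-dimethylhydroxylamine (Weinreb amide synthesis), which also converts α-branched esters and leaves tertiary carbamates alone.

Step 25
Reactants: 32 bis(N-methoxy-N-methylamide); 33 ethylmagnesium bromide
Product: 34 macrocyclic bis(ethyl ketone), C2 and C2' as propanoyl carbonyls
Conditions: EtMgBr (6 equiv), THF, 0 °C to rt; aq NH4Cl
Reagents that add atoms: ethylmagnesium bromide (33), CC[Mg]Br
Why: Weinreb ketone synthesis; the chelated tetrahedral adduct survives until work-up, so each amide takes up one ethyl group (C3 and its methyl group) and no tertiary alcohol forms.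

Step 26
Reactants: 34 bis(ethyl ketone); 35 formaldehyde
Product: 37 macrocyclic bis(quinolizidin-2-one) with C9, C9a, C9', C9a' as in 38 and C1, C3, C1', C3' as epimer mixtures, via bis(ammonium trifluoroacetate) 36 (not isolated)
Conditions: CF3CO2H/CH2Cl2 1:4, 0 °C to rt, evaporate; then aq CH2O (37 %, 2.2 equiv), EtOH (0.01 M), 70 °C; aq NaHCO3 work-up
Reagents that add atoms: formaldehyde (35), C=O
Why: Acidolysis of both carbamates, then a twofold intramolecular Mannich reaction: each piperidinium nitrogen condenses with 35 to the N5=C4 iminium ion, which the C3 enol of the ethyl ketone captures in a 6-endo-trig closure, in the way 2-(2-oxoalkyl)piperidines condense with aldehydes to give quinolizidin-2-ones. Attack through C1 would give an azetidine and does not compete, and the acidic medium protects the β-amino ketone from β-elimination.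

Step 27
Reactants: 37 bis(quinolizidin-2-one) stereoisomer mixture
Product: 38 petrosin A
Conditions: NaOMe (0.2 equiv), MeOH, rt to 40 °C; crystallisation or chromatography
Reagents that add atoms: none
Why: Base-catalysed epimerisation under thermodynamic control: C1 and C3 equilibrate through the enolates, and retro-Michael/Michael reaction is available as a slower correction at C9a, while C9 and C9' cannot move, so only the meso manifold is sampled. In each trans-fused unit the methyl group should settle equatorial and the C1 chain axial. The axial position costs only a contact with H3 and the nitrogen lone pair, whereas the equatorial position clashes with the equatorial C9 chain, and this arrangement is 1R,3R,9S,9aS/1'S,3'S,9'R,9a'R.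

## Compound list

1 | acrolein | C=CC=O | starting material
2 | 3-nitropropanal | O=CCC[N+](=O)[O-] | intermediate
3 | 1,1-dimethoxy-3-nitropropane | COC(CC[N+](=O)[O-])OC | intermediate
4 | cyclopent-2-en-1-ol (racemic) | OC1C=CCC1 | starting material
5 | cyclopent-2-en-1-yl methyl carbonate (racemic) | COC(=O)OC1C=CCC1 | intermediate
6 | (S)-3-(3,3-dimethoxy-1-nitropropyl)cyclopent-1-ene, C9a epimer pair | O=[N+]([O-])C(CC(OC)OC)[C@@H]1C=CCC1 | intermediate
7 | 1-[(1S)-cyclopent-2-en-1-yl]-3,3-dimethoxypropan-1-amine, C9a epimer pair | NC(CC(OC)OC)[C@@H]1C=CCC1 | intermediate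
8 | tert-butyl N-{(1R)-1-[(1S)-cyclopent-2-en-1-yl]-3,3-dimethoxypropyl}carbamate | CC(C)(C)OC(=O)N[C@H](CC(OC)OC)[C@@H]1C=CCC1 | intermediate
9 | allyl bromide | C=CCBr | starting material
10 | tert-butyl N-allyl-N-{(1R)-1-[(1S)-cyclopent-2-en-1-yl]-3,3-dimethoxypropyl}carbamate | C=CCN(C(=O)OC(C)(C)C)[C@H](CC(OC)OC)[C@@H]1C=CCC1 | intermediate
11 | tert-butyl (2R,3S)-3-(but-3-en-1-yl)-2-(2,2-dimethoxyethyl)-3,6-dihydro-2H-pyridine-1-carboxylate | C=CCC[C@H]1C=CCN(C(=O)OC(C)(C)C)[C@@H]1CC(OC)OC | intermediate
12 | tert-butyl (2R,3S)-3-(but-3-en-1-yl)-2-(2-oxoethyl)-3,6-dihydro-2H-pyridine-1-carboxylate | C=CCC[C@H]1C=CCN(C(=O)OC(C)(C)C)[C@@H]1CC=O | intermediate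
13 | 2-[(2R,3S)-1-(tert-butoxycarbonyl)-3-(but-3-en-1-yl)-1,2,3,6-tetrahydropyridin-2-yl]acetic acid | C=CCC[C@H]1C=CCN(C(=O)OC(C)(C)C)[C@@H]1CC(=O)O | intermediate
14 | methyl 2-[(2R,3S)-1-(tert-butoxycarbonyl)-3-(but-3-en-1-yl)-1,2,3,6-tetrahydropyridin-2-yl]acetate | C=CCC[C@H]1C=CCN(C(=O)OC(C)(C)C)[C@@H]1CC(=O)OC | intermediate
15 | (R)-3-(3,3-dimethoxy-1-nitropropyl)cyclopent-1-ene, C9a' epimer pair | O=[N+]([O-])C(CC(OC)OC)[C@H]1C=CCC1 | intermediate
16 | 1-[(1R)-cyclopent-2-en-1-yl]-3,3-dimethoxypropan-1-amine, C9a' epimer pair | NC(CC(OC)OC)[C@H]1C=CCC1 | intermediate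
17 | tert-butyl N-{(1S)-1-[(1R)-cyclopent-2-en-1-yl]-3,3-dimethoxypropyl}carbamate | CC(C)(C)OC(=O)N[C@@H](CC(OC)OC)[C@H]1C=CCC1 | intermediate
18 | tert-butyl N-allyl-N-{(1S)-1-[(1R)-cyclopent-2-en-1-yl]-3,3-dimethoxypropyl}carbamate | C=CCN(C(=O)OC(C)(C)C)[C@@H](CC(OC)OC)[C@H]1C=CCC1 | intermediate
19 | tert-butyl (2S,3R)-3-(but-3-en-1-yl)-2-(2,2-dimethoxyethyl)-3,6-dihydro-2H-pyridine-1-carboxylate | C=CCC[C@@H]1C=CCN(C(=O)OC(C)(C)C)[C@H]1CC(OC)OC | intermediate
20 | tert-butyl (2S,3R)-3-(but-3-en-1-yl)-2-(2-oxoethyl)-3,6-dihydro-2H-pyridine-1-carboxylate | C=CCC[C@@H]1C=CCN(C(=O)OC(C)(C)C)[C@H]1CC=O | intermediate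
21 | 2-[(2S,3R)-1-(tert-butoxycarbonyl)-3-(but-3-en-1-yl)-1,2,3,6-tetrahydropyridin-2-yl]acetic acid | C=CCC[C@@H]1C=CCN(C(=O)OC(C)(C)C)[C@H]1CC(=O)O | intermediate
22 | methyl 2-[(2S,3R)-1-(tert-butoxycarbonyl)-3-(but-3-en-1-yl)-1,2,3,6-tetrahydropyridin-2-yl]acetate | C=CCC[C@@H]1C=CCN(C(=O)OC(C)(C)C)[C@H]1CC(=O)OC | intermediate
23 | (Z)-but-2-ene-1,4-diol | OC/C=C\CO | starting material
24 | methyl 2-{(2S,3R)-1-(tert-butoxycarbonyl)-3-[(3E)-5-hydroxypent-3-en-1-yl]-1,2,3,6-tetrahydropyridin-2-yl}acetate | OC/C=C/CC[C@@H]1C=CCN(C(=O)OC(C)(C)C)[C@H]1CC(=O)OC | intermediate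
25 | dilithio alkoxide enolate of 24 | [Li+].[Li+].[O-]C/C=C/CC[C@@H]1C=CCN(C(=O)OC(C)(C)C)[C@H]1C=C([O-])OC | intermediate
26 | methyl 2-{(2R,3R)-1-(tert-butoxycarbonyl)-3-[(3E)-5-hydroxypent-3-en-1-yl]-1,2,3,6-tetrahydropyridin-2-yl}pent-4-enoate, C1' epimers | OC/C=C/CC[C@@H]1C=CCN(C(=O)OC(C)(C)C)[C@H]1C(CC=C)C(=O)OC | intermediate
27 | methyl 2-{(2R,3R)-1-(tert-butoxycarbonyl)-3-[(3E)-5-bromopent-3-en-1-yl]-1,2,3,6-tetrahydropyridin-2-yl}pent-4-enoate, C1' epimers | BrC/C=C/CC[C@@H]1C=CCN(C(=O)OC(C)(C)C)[C@H]1C(CC=C)C(=O)OC | intermediate
28 | lithium enolate of 14 | [Li+].C=CCC[C@H]1C=CCN(C(=O)OC(C)(C)C)[C@@H]1C=C([O-])OC | intermediate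
29 | open head-to-tail dimer (9S,9aS unit alkylated at C1 by the E-pentenylene bridge from C9' of the 9'R,9a'R unit; butenyl on C9, allyl on C1'; C1, C1' epimers) | C=CCC[C@H]1C=CCN(C(=O)OC(C)(C)C)[C@@H]1C(C(=O)OC)C/C=C/CC[C@@H]2C=CCN(C(=O)OC(C)(C)C)[C@H]2C(CC=C)C(=O)OC | intermediate
30 | 16-membered macrocyclic tetraene bis(N-Boc) dimethyl diester (new alkene E/Z; C1, C1' epimers) | C1=CCC[C@H]2C=CCN(C(=O)OC(C)(C)C)[C@@H]2C(C(=O)OC)C/C=C/CC[C@@H]3C=CCN(C(=O)OC(C)(C)C)[C@H]3C(C1)C(=O)OC | intermediate
31 | saturated macrocyclic bis(N-Boc-piperidine) dimethyl diester (C1, C1' epimers) | C1CCCC[C@H]2CCCN(C(=O)OC(C)(C)C)[C@@H]2C(C(=O)OC)CCCCC[C@@H]3CCCN(C(=O)OC(C)(C)C)[C@H]3C1C(=O)OC | intermediate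
32 | macrocyclic bis(N-methoxy-N-methylamide) (C1, C1' epimers) | C1CCCC[C@H]2CCCN(C(=O)OC(C)(C)C)[C@@H]2C(C(=O)N(C)OC)CCCCC[C@@H]3CCCN(C(=O)OC(C)(C)C)[C@H]3C1C(=O)N(C)OC | intermediate
33 | ethylmagnesium bromide | CC[Mg]Br | starting material
34 | macrocyclic bis(N-Boc-piperidine) bis(ethyl ketone) (C1, C1' epimers) | C1CCCC[C@H]2CCCN(C(=O)OC(C)(C)C)[C@@H]2C(C(=O)CC)CCCCC[C@@H]3CCCN(C(=O)OC(C)(C)C)[C@H]3C1C(=O)CC | intermediate
35 | formaldehyde | C=O | starting material
36 | macrocyclic bis(piperidinium trifluoroacetate) bis(ethyl ketone) | C1CCCC[C@H]2CCCN[C@@H]2C(C(=O)CC)CCCCC[C@@H]3CCCN[C@H]3C1C(=O)CC.OC(=O)C(F)(F)F.OC(=O)C(F)(F)F | intermediate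
37 | macrocyclic bis(quinolizidin-2-one), 9S,9aS,9'R,9a'R, epimer mixture at C1, C3, C1', C3' | CC1CN2CCC[C@@H]3CCCCCC4C(=O)C(C)CN5CCC[C@@H](CCCCCC(C1=O)[C@H]32)[C@H]45 | intermediate
38 | petrosin A | C[C@@H]1CN2CCC[C@@H]3CCCCC[C@@H]4C(=O)[C@@H](C)CN5CCC[C@@H](CCCCC[C@@H](C1=O)[C@H]32)[C@H]45 | target

## Step count and least certain steps

Total: 27 steps. Longest linear sequence: 19 steps (steps 1, 2 and 11 to 27).

**Step 7 (and its mirror, step 14), the key step.**

- *Risk:* the domino is an equilibrium with only a moderate driving force, so incomplete rearrangement is possible. Intermolecular metathesis of the terminal alkenes can build dimers and oligomers, and ruthenium hydrides from catalyst decay can move the new alkene towards C9.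
- *Fallback (sets out from 8, comes back at 11):* this makes the same C7=C8 bond without any metathesis.
  1. Oxidative cleavage of the cyclopentene of 8 (OsO4 cat., NMO, then NaIO4) would give the dialdehyde tert-butyl N-(4-formyl-1,1-dimethoxy-7-oxoheptan-3-yl)carbamate F1, with C9 and C9a as in 8.
  2. A one-flask aza-Michael/intramolecular Wittig annulation with vinyltriphenylphosphonium bromide and NaH in THF would tie nitrogen to C6 and close ring B onto the nearer, C8 aldehyde. A six-membered ring is far easier here than a nine-membered one. The product is tert-butyl 2-(2,2-dimethoxyethyl)-3-(3-oxopropyl)-3,6-dihydro-2H-pyridine-1-carboxylate F2.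
  3. Methylenation of F2 with Ph3P=CH2 returns 11.
- *Weak point of the fallback:* C9 is α to an aldehyde in F1, so base contact has to be short.

**Step 21 (union by enolate alkylation).**

- *Risk:* the carbamate nitrogen can be lost from the enolate by β-elimination on warming. Proton exchange with the α-CH of the ester in 27 can occur, and a bimolecular alkylation run at 1:1 stoichiometry may not reach completion.
- *Fallback (sets out from 14, comes back at 29):* the hard enolate is replaced by a soft one.
  1. Enolate 28 is trapped at −78 °C with allyl chloroformate, a reaction that needs no warming. This gives the mixed malonate 1-allyl 3-methyl 2-[1-(tert-butoxycarbonyl)-3-(but-3-enyl)-1,2,3,6-tetrahydropyridin-2-yl]propanedioate F3.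
  2. The sodium salt of F3 (NaH, THF/DMF, rt) is too weak a base to expel a carbamate anion, and it can be alkylated with 27 at leisure to give the quaternary malonate dimer F4.
  3. Pd(PPh3)4 with HCO2H/Et3N in warm dioxane removes the allyl ester with decarboxylation and gives 29.

**Step 22 (macrocyclic ring-closing metathesis).**

- *Risk:* oligomerisation can outrun closure. The ester carbonyl can chelate the alkylidene formed at the C1' allyl group. If forcing conditions are then needed, the internal alkene of the first bridge may enter the exchange, which leads to scrambling of the bridges or to back-biting into an eight-membered ring.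
- *Fallback (sets out from 24, comes back at 31):* the first bridge is saturated before any diene is exposed to the catalyst.
  1. Hydrogenation of 24 (H2, PtO2) gives the saturated hydroxy ester methyl 2-[1-(tert-butoxycarbonyl)-3-(5-hydroxypentyl)piperidin-2-yl]acetate F5.
  2. Allylation under the conditions of step 19 gives the C1'-allyl hydroxy ester F6.
  3. I2, PPh3 and imidazole give the primary iodide F7.
  4. Alkylation of enolate 28 with F7 (THF/DMPU, −78 to −20 °C) gives the open dimer with a saturated bridge F8.
  5. Ring-closing metathesis of F8, whose only acyclic alkenes are the two terminal ones, gives the macrocyclic diene F9. Hydrogenation as in step 23 then gives 31.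
- *Cost of the fallback:* the electrophile in the union is less reactive.

**Step 26 (twofold Mannich closure).**

- *Risk:* formaldehyde can over-react by aminal bridging of the two nitrogens, by hydroxymethylation at C1 or C3, or by a second aminomethylation. The amine can also be lost by β-elimination from the free amino ketone if the medium drifts towards neutral.
- *Fallback (sets out from 32, comes back at 37):* ring A is closed at N5–C4 instead of C3–C4, with no formaldehyde.
  1. Isopropenylmagnesium bromide converts 32 into the macrocyclic bis(isopropenyl ketone) F10.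
  2. CF3CO2H removes the carbamates to give the bis(ammonium trifluoroacetate) of the amino enone F11.
  3. Neutralisation with aq NaHCO3 lets each nitrogen add to its own enone terminus in a 6-endo-trig aza-Michael reaction, which gives 37.

**Step 27 (equilibration).**

- *Risk:* the solution equilibrium may populate several stereoisomers, because the strain of the 16-membered ring can offset the local preference for an axial C1 chain. It may, for example, favour arrangements epimeric at C9a. Long base contact may also erode material through irreversible reactions of the ring-opened enone.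
- *Fallback (sets out from 37, comes back at 38):* the single solution equilibrium is replaced by a crystallisation-induced diastereomer transformation. The epimerising base is used in a solvent from which the centrosymmetric 38 crystallises, so that the solid drains the equilibrium and the mother liquors are re-equilibrated. No new compound is involved.

## Further compounds

F1 | step 7 | tert-butyl N-(4-formyl-1,1-dimethoxy-7-oxoheptan-3-yl)carbamate, C9 and C9a as in 8 | CC(C)(C)OC(=O)N[C@H](CC(OC)OC)[C@H](C=O)CCC=O
F2 | step 7 | tert-butyl 2-(2,2-dimethoxyethyl)-3-(3-oxopropyl)-3,6-dihydro-2H-pyridine-1-carboxylate, C9 and C9a as in 11 | O=CCC[C@H]1C=CCN(C(=O)OC(C)(C)C)[C@@H]1CC(OC)OC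
F3 | step 21 | 1-allyl 3-methyl 2-[1-(tert-butoxycarbonyl)-3-(but-3-enyl)-1,2,3,6-tetrahydropyridin-2-yl]propanedioate | C=CCC[C@H]1C=CCN(C(=O)OC(C)(C)C)[C@@H]1C(C(=O)OC)C(=O)OCC=C
F4 | step 21 | quaternary malonate dimer (F3 alkylated at C1 by 27) | C=CCC[C@H]1C=CCN(C(=O)OC(C)(C)C)[C@@H]1C(C(=O)OC)(C(=O)OCC=C)C/C=C/CC[C@@H]2C=CCN(C(=O)OC(C)(C)C)[C@H]2C(CC=C)C(=O)OC
F5 | step 22 | methyl 2-[1-(tert-butoxycarbonyl)-3-(5-hydroxypentyl)piperidin-2-yl]acetate, 9'R series | OCCCCC[C@@H]1CCCN(C(=O)OC(C)(C)C)[C@H]1CC(=O)OC
F6 | step 22 | methyl 2-[1-(tert-butoxycarbonyl)-3-(5-hydroxypentyl)piperidin-2-yl]pent-4-enoate, C1' epimers | OCCCCC[C@@H]1CCCN(C(=O)OC(C)(C)C)[C@H]1C(CC=C)C(=O)OC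
F7 | step 22 | methyl 2-[1-(tert-butoxycarbonyl)-3-(5-iodopentyl)piperidin-2-yl]pent-4-enoate, C1' epimers | ICCCCC[C@@H]1CCCN(C(=O)OC(C)(C)C)[C@H]1C(CC=C)C(=O)OC
F8 | step 22 | open dimer with saturated bridge C9'···C1 | C=CCC[C@H]1C=CCN(C(=O)OC(C)(C)C)[C@@H]1C(C(=O)OC)CCCCC[C@@H]2CCCN(C(=O)OC(C)(C)C)[C@H]2C(CC=C)C(=O)OC
F9 | step 22 | macrocyclic diene (C7=C8 and Cc=Cd) bis(N-Boc) dimethyl diester | C1=CCC[C@H]2C=CCN(C(=O)OC(C)(C)C)[C@@H]2C(C(=O)OC)CCCCC[C@@H]3CCCN(C(=O)OC(C)(C)C)[C@H]3C(C1)C(=O)OC
F10 | step 26 | macrocyclic bis(N-Boc-piperidine) bis(isopropenyl ketone) | C1CCCC[C@H]2CCCN(C(=O)OC(C)(C)C)[C@@H]2C(C(=O)C(C)=C)CCCCC[C@@H]3CCCN(C(=O)OC(C)(C)C)[C@H]3C1C(=O)C(C)=C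
F11 | step 26 | macrocyclic bis(piperidinium trifluoroacetate) bis(isopropenyl ketone) | C1CCCC[C@H]2CCCN[C@@H]2C(C(=O)C(C)=C)CCCCC[C@@H]3CCCN[C@H]3C1C(=O)C(C)=C.OC(=O)C(F)(F)F.OC(=O)C(F)(F)F
F0 | step 27 | none | none
A1 | alternative 1 | quinolizidine ketal half with two triphenylphosphonium ylide termini | C[C@@H]1CN2CCC[C@H](CCC=P(c3ccccc3)(c3ccccc3)c3ccccc3)[C@H]2[C@@H](CC=P(c3ccccc3)(c3ccccc3)c3ccccc3)C14OCCO4
A2 | alternative 1 | mirror-image-core quinolizidine ketal half with two aldehyde termini | C[C@H]1CN2CCC[C@@H](CCC=O)[C@@H]2[C@H](CC=O)C13OCCO3
A3 | alternative 1 | macrocyclic (Z,Z)-diene bis-ketal | C[C@@H]1CN2CCC[C@@H]3CC/C=C\C[C@@H]4C6(OCCO6)[C@@H](C)CN5CCC[C@@H](CC/C=C\C[C@@H](C17OCCO7)[C@H]32)[C@H]45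
A4 | alternative 2 | macrocyclic bis-nitrone | C[C@@H]1C[N+]([O-])=C2CC[C@@H]3CCCCC[C@@H]4C(=O)[C@@H](C)C[N+]([O-])=C5CC[C@@H](CCCCC[C@@H](C1=O)[C@H]32)[C@H]45
A5 | alternative 2 | macrocyclic bis-oxaziridine | C[C@@H]1CN2OC23CC[C@@H]4CCCCC[C@@H]5C(=O)[C@@H](C)CN6OC67CC[C@@H](CCCCC[C@@H](C1=O)[C@H]43)[C@H]57
A6 | alternative 2 | macrocyclic bis(quinolizidine-2,6-dione) | C[C@@H]1CN2C(=O)CC[C@@H]3CCCCC[C@@H]4C(=O)[C@@H](C)CN5C(=O)CC[C@@H](CCCCC[C@@H](C1=O)[C@H]32)[C@H]45
A7 | alternative 3 | macrocyclic diyne dialdehyde | O=C[C@H](C)CN1CCC[C@@H]2CCCCC#C[C@@H]3N(C[C@H](C)C=O)CCC[C@H]3CCCCC#C[C@@H]12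
A8 | alternative 3 | macrocyclic bis(allylic triethylsilyl ether) | C[C@@H]1CN2CCC[C@@H]3CCCC/C=C4/[C@H](O[Si](CC)(CC)CC)[C@@H](C)CN5CCC[C@@H](CCCC/C=C(/[C@H]1O[Si](CC)(CC)CC)[C@H]32)[C@H]45
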